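## Structural features

The target 16 is a bicyclo[3.3.1]nonane-2,4,9-trione. Ring A (C1–C5 with C9) is an enolised 2-acylcyclohexane-1,3-dione with the 2-methylpropanoyl group on C3; ring B (C5–C8 with C1 and C9) is a cyclohexanone that shares C1, C9 and C5 with ring A. There are three stereocentres: the quaternary bridgeheads C1 (prenyl) and C5 (methyl), whose relative configuration is fixed by the bridge, and C7, whose prenyl group is endo, on the face of ring B from which the C2–C3–C4 bridge departs. C7, the quaternary C8 (gem-dimethyl) and the quaternary C1 are contiguous, so the C1–C8 bond joins two fully substituted carbons. The fragile groups are the acidic β-triketone (tautomers, O- versus C-reactivity) and the two trisubstituted alkenes, which can cyclise onto the enol oxygen under strong acid. The real difficulties are the C1–C8 bond, the absolute configuration of two bridgeheads that face each other across the C9 ketone, and the endo orientation at C7, which simple steric approach control does not deliver. The key step exploits two features: C1, C2, C3, C4, C5 and C9 with their three oxygens are a C-acylated, C-methylated, C-prenylated phloroglucinol in disguise, and the first carbon of the endo C7 prenyl group (C1′) lies within bonding distance of C3, so a C3–C1′ bond completes an adamantane with C1, C3, C5 and C7 as bridgeheads.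

## Logic of the disconnections

16 to 15: the C2′=C3′ double bond of the C7 side chain is cut (Wittig transform). This removes three carbons and leaves a C7–CH2–CHO arm; no stereocentre is involved. The forward step must olefinate an enolisable aldehyde in the presence of the acidic triketone, so the ylide is used in excess and the triketone travels as its enolate.

15 to 14 to 13: the C1′–C2′ bond is cut (one-carbon homologation through the enol ether 14). This takes the side chain back to a formyl group on C7, the oxidation level that an enal delivers. The forward demand is that the C7–H bond of 13 is never broken, since C7 is α to the aldehyde only at this stage.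

13 to 12: here a bond is added in the retrosynthetic sense, C3–C1′. The free endo aldehyde 13 is configurationally labile at C7, whereas its internal aldol 12 is a rigid cage that can form only from the endo epimer. Storing 13 as 12 turns the C7 problem into a thermodynamic one. The forward demand is that the retro-aldol release is coupled to an immediate, irreversible capture of the aldehyde.

12 to 5 and 9: the bonds C3–C1′, C1–C8 and C5–C6 are cut; in the forward sense the cascade passes through 10 and 11. The three nucleophilic ring carbons of an acylphloroglucinol are matched with the three electrophilic carbons of an α-(halomethyl) enal, and all five stereocentres and two rings go back to two achiral pieces. The forward demands are three.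
- Face selection at C5 must come from a chiral ion pair.
- The first alkylation must choose the methyl-bearing carbon over the prenyl-bearing one. The leaving group in 9 is kept as bromide so that the intermolecular bond is made by direct SN2 at CH2. This pairs the less hindered ring carbon with the less hindered electrophilic carbon and leaves the congested C1–C8 bond to the intramolecular Michael step.
- 5 is used unprotected. Each of its three oxygens has to become an enolate oxygen during the cascade, so a cap on any of them would stop the Michael or the aldol closure. Site selection therefore cannot be bought with protecting groups; it remains the weak point.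

5 to 3 and 4, then 3 to 1 and 2: the aryl–CH2 bond and the aryl–acyl bond are cut. Both are standard electrophilic substitutions of a phloroglucinol. Symmetry of 1 makes the acylation regiochemically unambiguous, and 3 has a single free ring carbon. The forward demand is to stop the prenylation at mono-C-alkylation.

9 to 8 to 7 to 6: the C–Br bond, then one C=O, then both ester carbonyls are taken back. A β,β-disubstituted enal cannot be α-hydroxymethylated in a Baylis–Hillman manner, so the C6 skeleton is taken from an isopropylidene malonate in which the tetrasubstituted alkene already exists. The symmetric diol 7 needs only one oxidation and one substitution. The forward demand is to stop the oxidation at the mono-aldehyde.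

## Other disconnections considered

Alternative 1: Cut of C1–C8 in a bicycle that still lacks the C1 prenyl group, the C3 acyl group and the C7 carbon chain.
- Forward step: Me3SiOTf opens the enantiopure epoxide of the dienone A1 at its tertiary carbon C8. One of the two diastereotopic methoxy-enone carbons (the future C1) attacks, closing ring B to A2.
- In its favour: the absolute configuration comes from a stoichiometric stereocentre (the epoxide carbon, future C7) through a six-membered transition state, so C5 and C1 are set together without reliance on a catalyst. The C5 methyl group is placed on the monocycle, so there is no competition between a methyl- and a prenyl-bearing carbon. On both of these points the alternative is better than the chosen plan.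
- Against it here: A2 is far from 16. C1 needs bridgehead metalation and prenylation, and C3 needs acylation. The C7 hydroxyl is exo, on the face opposite to where the prenyl group must stand, and must be exchanged for carbon with control of configuration next to the quaternary C8. The stereocentre that carried the information is then destroyed. The α-carbon of a vinylogous ester is also a weak nucleophile towards the cation, so the cyclisation may need a lower oxidation level at C2 and a later allylic oxidation.
- Comparison: on structure, both plans build ring B onto a preformed ring A, but the chosen plan brings C7 in with its carbon substituent already endo and with the C1 and C3 substituents in place. On mechanism, cationic substrate control is more predictable than a catalyst-controlled anionic cascade. On step economy, the alternative would need roughly three times as many operations after ring closure, plus the enantioselective synthesis of A1.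

Alternative 2: Cut of C5–C6.
- Forward step: Pd2(dba)3 (zerovalent palladium) with a chiral DACH-phenyl diphosphine ionises the allylic carbonate of the achiral triketone A3. C5, one of two enantiotopic dicarbonyl carbons, attacks the allyl terminus C6 and gives A4.
- In its favour: this is a catalytic desymmetrisation of an achiral substrate that makes C1 and C5 stereogenic in one event. The two competing carbons are truly enantiotopic, so a wrong choice costs enantiomeric purity and not constitution; on this point the alternative is better than the chosen plan. The exocyclic C7 methylidene is a flexible handle: hydroboration from the exo face could give the endo C7 formyl oxidation level of 13.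
- Against it here: A3 already contains the vicinal quaternary pair C1–C8. The hardest bond of the target is therefore moved into the precursor and not solved by the key step. C5 emerges with hydrogen and must be methylated at a non-enolisable bridgehead between two carbonyls, and C3 must still be acylated. The triketone of A3 can also close through oxygen.
- Comparison: both plans rely on a chiral catalyst that distinguishes two ring carbons, and in that respect they are equal. On mechanism, the outer-sphere allylation is well understood, but the stereocentres are set far from the ligand-bound terminus. On step economy, the alternative is clearly longer, because three substituents (C5 methyl, C3 acyl, C7 prenyl) are added after the bicycle exists.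

Alternative 3: Cut of C1–C2.
- Forward step: (2-biphenylyl)(tBu)2PAu(NCMe)SbF6 (monovalent gold) activates the ethoxy ynone of A5. The silyl enol ether attacks through C1 at alkyne carbon C2 in a 6-endo-dig closure of ring A, giving A6.
- In its favour: A6 carries every carbon of 16 except the acyl group, so only C3 acylation and cleavage of the ethyl enol ether remain. This is the best economy after the key step, and better than the chosen plan. The closure is regiochemically unambiguous and forms the hindered C1 quaternary centre without a new independent stereocentre, again a point on which it is better. The triketone stays masked as a vinylogous ester.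
- Against it here: all stereochemical work is pushed into A5. This is a pentasubstituted cyclohexane with a quaternary C5, a C7 prenyl group cis to the acyl arm (the endo series) and a tetrasubstituted silyl enol ether formed towards the hindered C1. An enantioselective route to A5 would be long, and nothing in it corrects C7 the way the aldol tether does. The ynol ether ynone is sensitive to hydration.
- Comparison: on structure, this plan closes ring A last and the chosen plan closes ring B last. On mechanism, carbophilic alkyne activation is cleaner in site selection than the anionic cascade. On step economy, the total count would be well above that of the chosen plan, although the part after the key step is shorter.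

Key step: step 6

Remark: the cinchona salt is chosen, from the two pseudo-enantiomers, to expose the face of C5 that leads to 12.
Remark: enolised triketones are drawn as the 4-hydroxy-3-ene tautomer; the tautomers interconvert.
Remark: the configurations of 12 and 16 agree when traced on an adamantane model (C7 chain endo, same sense at C1 and C5, hydroxyl of 12 on the C4/C6 side).
Remark: the Michael closure in step 6 does not fix C7, so its aldehyde product is numbered 11 as the pair of interconverting C7 epimers; the single endo epimer that the retro-aldol of step 7 releases is numbered 13.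

## Route

Step 1
Reactants: 1 2-methylbenzene-1,3,5-triol; 2 2-methylpropanoyl chloride
Product: 3 1-(2,4,6-trihydroxy-3-methylphenyl)-2-methylpropan-1-one
Conditions: AlCl3 (4 equiv), PhNO2–CH2Cl2, 0 → 60 °C; aq. HCl
Reagents that add atoms: none
Why: Friedel–Crafts C-acylation of a phloroglucinol; the two free ring positions of 1 are equivalent by symmetry and the first acyl group deactivates the ring against a second acylation.

Step 2
Reactants: 3 1-(2,4,6-trihydroxy-3-methylphenyl)-2-methylpropan-1-one; 4 1-bromo-3-methylbut-2-ene
Product: 5 1-[2,4,6-trihydroxy-3-methyl-5-(3-methylbut-2-enyl)phenyl]-2-methylpropan-1-one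
Conditions: 4 (1.0 equiv), 5% aq. KOH, 0 °C
Reagents that add atoms: none
Why: C-prenylation of an acylphloroglucinolate in water, where solvation of the oxygens favours attack through carbon; the only unsubstituted ring carbon is alkylated with re-aromatisation, and one equivalent of 4 at 0 °C limits dearomatising over-alkylation.

Step 3
Reactants: 6 diethyl 2-(propan-2-ylidene)propanedioate
Product: 7 2-(propan-2-ylidene)propane-1,3-diol
Conditions: iBu2AlH (4.5 equiv), CH2Cl2, −78 → 0 °C; aq. KNa tartrate
Reagents that add atoms: none
Why: 1,2-reduction of both esters of an alkylidene malonate by iBu2AlH in a non-coordinating solvent; the tetrasubstituted alkene is too hindered for conjugate hydride delivery.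

Step 4
Reactants: 7 2-(propan-2-ylidene)propane-1,3-diol
Product: 8 2-(hydroxymethyl)-3-methylbut-2-enal
Conditions: MnO2 (10 equiv), CH2Cl2, 23 °C, stopped before full conversion
Reagents that add atoms: none
Why: allylic alcohol oxidation with MnO2; the two hydroxymethyl groups of 7 are equivalent, and after the first oxidation the remaining alcohol sits on an electron-poor alkene and should react more slowly, so mono-oxidation can be held.

Step 5
Reactants: 8 2-(hydroxymethyl)-3-methylbut-2-enal
Product: 9 2-(bromomethyl)-3-methylbut-2-enal
Conditions: PBr3 (0.4 equiv), Et2O, 0 °C
Reagents that add atoms: phosphorus tribromide, BrP(Br)Br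
Why: conversion of a primary allylic alcohol into the bromide through its phosphite ester (SN2); any transposed tertiary bromide should equilibrate to the conjugated primary bromide 9, and the aldehyde is inert at 0 °C.

Step 6
Reactants: 5 1-[2,4,6-trihydroxy-3-methyl-5-(3-methylbut-2-enyl)phenyl]-2-methylpropan-1-one; 9 2-(bromomethyl)-3-methylbut-2-enal
Product: 12 10-hydroxy-5,8,8-trimethyl-1-(3-methylbut-2-enyl)-3-(2-methylpropanoyl)adamantane-2,4,9-trione (adamantane alcohol; C10 = C1′; hydroxyl on the C4/C6 side), via C5-alkylated cyclohexadienone 10 (not isolated), via C7-epimeric Michael aldehyde 11 (not isolated)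
Conditions: CsOH·H2O (5 equiv), N-(9-anthracenylmethyl)-O-allylcinchonidinium or -cinchoninium bromide (20 mol %, pseudo-enantiomer chosen for the C5 configuration), 4 Å MS, CH2Cl2, −50 °C; aq. NH4Cl
Reagents that add atoms: none
Why: Solid CsOH gives the phloroglucinolate of 5, held as a chiral ion pair by the cinchona-derived cation, and its methyl-bearing carbon C5 displaces the primary allylic bromide of 9 by SN2 to give 10; this is the alkylative dearomatisation–annulation of acylphloroglucinols with α-(halomethyl) enals, known also under cinchona phase-transfer catalysis. Ring B then closes by a 6-endo-trig Michael addition of the enolate carbon C1 to the β,β-dimethyl carbon C8, and C-protonation of the resulting aldehyde enolate gives 11 as a pair of interconverting C7 epimers; the third ring closes from the endo epimer by a 6-exo-trig aldol addition of C3 to the formyl carbon. C5 is set by the face of the arene that the ion pair leaves open, and C1 follows from C5 because the three-atom bridge C6–C7–C8 can span only one face of ring A. C7 is set under thermodynamic control: Michael addition and enolisation of the aldehyde are reversible, only the endo aldehyde can reach C3, and the strain-free adamantane is the sink. C3 is fixed by the cage, and the carbinol carbon should place its hydroxyl on the C4/C6 side, away from the axial C8 methyl group, which is of no consequence because this centre is removed in step 7. The selectivity that the step needs and that the substrate secures least is that of site: C5 must be alkylated in preference to the prenyl-bearing C1, and only the smaller size of methyl supports this. The bromide is chosen so that the intermolecular bond is made by direct SN2 at CH2, pairing the less hindered ring carbon with the less hindered electrophilic carbon, and the three oxygens are left free because a cap on any of them would stop the Michael or the aldol closure. C- over O-alkylation is helped by the soft allylic bromide in CH2Cl2 at low temperature.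

Step 7
Reactants: 12 10-hydroxy-5,8,8-trimethyl-1-(3-methylbut-2-enyl)-3-(2-methylpropanoyl)adamantane-2,4,9-trione
Product: 14 4-hydroxy-7-(2-methoxyethenyl)-5,8,8-trimethyl-1-(3-methylbut-2-enyl)-3-(2-methylpropanoyl)bicyclo[3.3.1]non-3-ene-2,9-dione (E/Z mixture; C1 C5 C7 as in 16), via endo C7 aldehyde 13 (not isolated)
Conditions: MeOCH2PPh3Cl (4 equiv), KN(SiMe3)2 (3.8 equiv), THF, 0 °C; then 12, −78 → 0 °C; aq. NH4Cl
Reagents that add atoms: (methoxymethyl)triphenylphosphonium chloride, COC[P+](c1ccccc1)(c1ccccc1)c1ccccc1.[Cl-]
Why: The first equivalent of ylide deprotonates the carbinol, and the alkoxide fragments by retro-aldol because the leaving group is the highly stabilised triketone enolate, which releases the single endo epimer 13; the unstabilised ylide then olefinates 13 (Wittig reaction) faster than it can enolise. C7 keeps its endo configuration because its C–H bond is not broken, and the enolate protects C2 and C4 while the C9 ketone is too hindered to react.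

Step 8
Reactants: 14 4-hydroxy-7-(2-methoxyethenyl)-5,8,8-trimethyl-1-(3-methylbut-2-enyl)-3-(2-methylpropanoyl)bicyclo[3.3.1]non-3-ene-2,9-dione
Product: 15 2-[4-hydroxy-5,8,8-trimethyl-1-(3-methylbut-2-enyl)-3-(2-methylpropanoyl)-2,9-dioxobicyclo[3.3.1]non-3-en-7-yl]acetaldehyde (C1, C5, C7 as in 16)
Conditions: 1 M aq. HCl–THF (1:2), 23 °C
Reagents that add atoms: water, O
Why: Acid-catalysed hydrolysis of a methyl enol ether (protonation at C1′, hemiacetal, loss of methanol); dilute acid at room temperature should leave the prenyl groups alone, and the water-rich medium favours capture of the oxocarbenium ion by water over capture by the neighbouring enol.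

Step 9
Reactants: 15 2-[4-hydroxy-5,8,8-trimethyl-1-(3-methylbut-2-enyl)-3-(2-methylpropanoyl)-2,9-dioxobicyclo[3.3.1]non-3-en-7-yl]acetaldehyde
Product: 16 (1R,5R,7R)-4-hydroxy-5,8,8-trimethyl-1,7-bis(3-methylbut-2-enyl)-3-(2-methylpropanoyl)bicyclo[3.3.1]non-3-ene-2,9-dione (CNP0265287.1)
Conditions: iPrPPh3I (3.5 equiv), n-BuLi (3.3 equiv), THF, 0 °C; then 15, −78 → 0 °C; aq. NH4Cl
Reagents that add atoms: triphenyl(propan-2-yl)phosphonium iodide, CC(C)[P+](c1ccccc1)(c1ccccc1)c1ccccc1.[I-]
Why: Wittig olefination with the isopropylidene ylide, the standard way to finish a prenyl group; the first equivalent turns the triketone into its unreactive lithium enolate, and any aldol-closed form of 15 reopens under the basic conditions. No stereocentre is touched.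

## Compound list

1 | 2-methylbenzene-1,3,5-triol | Cc1c(O)cc(O)cc1O | starting material
2 | 2-methylpropanoyl chloride | CC(C)C(Cl)=O | starting material
3 | 1-(2,4,6-trihydroxy-3-methylphenyl)-2-methylpropan-1-one | CC(C)C(=O)c1c(O)cc(O)c(C)c1O | intermediate
4 | 1-bromo-3-methylbut-2-ene | CC(C)=CCBr | starting material
5 | 1-[2,4,6-trihydroxy-3-methyl-5-(3-methylbut-2-enyl)phenyl]-2-methylpropan-1-one | CC(C)C(=O)c1c(O)c(C)c(O)c(CC=C(C)C)c1O | intermediate
6 | diethyl 2-(propan-2-ylidene)propanedioate | CCOC(=O)C(=C(C)C)C(=O)OCC | starting material
7 | 2-(propan-2-ylidene)propane-1,3-diol | CC(C)=C(CO)CO | intermediate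
8 | 2-(hydroxymethyl)-3-methylbut-2-enal | CC(C)=C(CO)C=O | intermediate
9 | 2-(bromomethyl)-3-methylbut-2-enal | CC(C)=C(C=O)CBr | intermediate
10 | 2-{[2,4-dihydroxy-1-methyl-3-(3-methylbut-2-enyl)-5-(2-methylpropanoyl)-6-oxocyclohexa-2,4-dien-1-yl]methyl}-3-methylbut-2-enal (C5-alkylated cyclohexadienone, present as its enolate; quaternary carbon = C5) | CC(C)C(=O)C1=C(O)C(CC=C(C)C)=C(O)[C@](C)(CC(C=O)=C(C)C)C1=O | intermediate (not isolated)
11 | 4-hydroxy-5,8,8-trimethyl-1-(3-methylbut-2-enyl)-3-(2-methylpropanoyl)-2,9-dioxobicyclo[3.3.1]non-3-ene-7-carbaldehyde (Michael adduct; both C7 epimers, interconverting through the aldehyde enolate; C1 and C5 as in 16) | O=CC1C[C@@]2(C)C(=O)[C@](CC=C(C)C)(C(=O)C(C(=O)C(C)C)=C2O)C1(C)C | intermediate (not isolated)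
12 | 10-hydroxy-5,8,8-trimethyl-1-(3-methylbut-2-enyl)-3-(2-methylpropanoyl)adamantane-2,4,9-trione (numbered as the bicycle, C10 = C1′ joining C3 and C7; hydroxyl on the C4/C6 side) | O[C@@H]3[C@@H]1C[C@@]2(C)C(=O)[C@](CC=C(C)C)(C(=O)[C@]3(C(=O)C(C)C)C2=O)C1(C)C | intermediate
13 | 4-hydroxy-5,8,8-trimethyl-1-(3-methylbut-2-enyl)-3-(2-methylpropanoyl)-2,9-dioxobicyclo[3.3.1]non-3-ene-7-carbaldehyde (single epimer, formyl endo; C1, C5, C7 as in 16) | O=C[C@@H]1C[C@@]2(C)C(=O)[C@](CC=C(C)C)(C(=O)C(C(=O)C(C)C)=C2O)C1(C)C | intermediate (not isolated)
14 | 4-hydroxy-7-(2-methoxyethenyl)-5,8,8-trimethyl-1-(3-methylbut-2-enyl)-3-(2-methylpropanoyl)bicyclo[3.3.1]non-3-ene-2,9-dione (E/Z mixture at the enol ether; C1, C5, C7 as in 16) | COC=C[C@@H]1C[C@@]2(C)C(=O)[C@](CC=C(C)C)(C(=O)C(C(=O)C(C)C)=C2O)C1(C)C | intermediate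
15 | 2-[4-hydroxy-5,8,8-trimethyl-1-(3-methylbut-2-enyl)-3-(2-methylpropanoyl)-2,9-dioxobicyclo[3.3.1]non-3-en-7-yl]acetaldehyde (C1, C5, C7 as in 16) | O=CC[C@@H]1C[C@@]2(C)C(=O)[C@](CC=C(C)C)(C(=O)C(C(=O)C(C)C)=C2O)C1(C)C | intermediate
16 | (1R,5R,7R)-4-hydroxy-5,8,8-trimethyl-1,7-bis(3-methylbut-2-enyl)-3-(2-methylpropanoyl)bicyclo[3.3.1]non-3-ene-2,9-dione | CC(C)=CC[C@@H]1C[C@@]2(C)C(=O)[C@](CC=C(C)C)(C(=O)C(C(=O)C(C)C)=C2O)C1(C)C | target

## Step count and least certain steps

Total: 9 steps. Longest linear sequence: 7 steps (6 → 7 → 8 → 9 → 12 → 14 → 15 → 16); the arene branch (1 → 3 → 5) has 2 steps.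

Step 6 (key step). The most likely failure is poor site discrimination in the first alkylation: the methyl- and prenyl-bearing carbons differ only in steric demand, and attack at C1 leads to the skeleton with methyl and prenyl transposed. Linked to it, the ion pair may read the two flanks of an unsymmetrical arene less well than those of a symmetrical one, which would erode face selection. The fallback changes the activation of the electrophile from SN2 to a π-allyl. 8 would be converted (Boc2O, DMAP) into tert-butyl (2-formyl-3-methylbut-2-enyl) carbonate F1. F1 would be coupled with 5 under Pd2(dba)3 (zerovalent palladium) and one enantiomer of the DACH-phenyl diphosphine in THF, a dearomatising allylic alkylation of the kind known for acylphloroglucinols. The ligated allyl cation is attacked at its CH2 terminus, and the large chiral pocket should be more sensitive than a bromide to the substituent on the attacked ring carbon while also supplying face selection. The product is 10, which LiN(SiMe3)2 in the same flask carries on to 12. This fallback sets out from 5 and 8 and returns to the route at 10.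

Step 7. The most likely failure is slow interception of the released aldehyde. The basic ylide could then enolise 13, causing epimerisation at C7 into the exo series that cannot re-close, or the enolate–aldehyde could simply re-close to 12 on work-up. The fallback is capture by a more nucleophilic, less basic organocerium reagent followed by deoxygenation and metathesis. 12 with CH2=CHMgBr/CeCl3 (THF, −78 °C) should give 4-hydroxy-7-(1-hydroxyprop-2-enyl)-5,8,8-trimethyl-1-(3-methylbut-2-enyl)-3-(2-methylpropanoyl)bicyclo[3.3.1]non-3-ene-2,9-dione F2. O-methylation of the enol (Me3SiCHN2) and acetylation (Ac2O, DMAP) would give the methyl enol ether acetate F3. Pd(PPh3)4 with HCO2NH4 should deliver hydride to the more substituted allyl terminus and give the C7 allyl compound 4-methoxy-5,8,8-trimethyl-1-(3-methylbut-2-enyl)-3-(2-methylpropanoyl)-7-(prop-2-enyl)bicyclo[3.3.1]non-3-ene-2,9-dione F4. Cross-metathesis with 2-methylbut-2-ene (second-generation Grubbs catalyst RuCl2(=CHPh)(H2IMes)(PCy3)) would give the methyl ether of the target F5. LiCl in DMSO at 120 °C would cleave the methyl ether to 16. This fallback sets out from 12 and returns at 16.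

Step 8. The most likely failure is internal capture of the oxocarbenium ion by the neighbouring enol (through C3 or oxygen, closing a seven-membered ring) in competition with water, or acid-promoted cyclisation of the enol onto the C1 prenyl group. The fallback avoids any cation next to the enol by hydroboration in place of enol ether hydrolysis. 12 with Ph3P=CH2 (from MePPh3Br and KN(SiMe3)2) under the conditions of step 7 should give the vinyl compound 7-ethenyl-4-hydroxy-5,8,8-trimethyl-1-(3-methylbut-2-enyl)-3-(2-methylpropanoyl)bicyclo[3.3.1]non-3-ene-2,9-dione F6. 9-BBN, which selects the monosubstituted alkene over the two trisubstituted ones, then NaBO3, would give the primary alcohol 4-hydroxy-7-(2-hydroxyethyl)-5,8,8-trimethyl-1-(3-methylbut-2-enyl)-3-(2-methylpropanoyl)bicyclo[3.3.1]non-3-ene-2,9-dione F7. Oxidation with SO3·pyridine, DMSO and iPr2NEt would give 15. This fallback sets out from 12 and returns at 15.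

Step 4. The most likely failure is oxidation that does not stop at the mono-aldehyde, with loss of material to the dialdehyde. The fallback differentiates the two hydroxyls before oxidation. 7 with NaH and tBuMe2SiCl (1 equiv) would give 2-{[tert-butyl(dimethyl)silyl]oxymethyl}-3-methylbut-2-en-1-ol F8. MnO2 oxidation would give 2-{[tert-butyl(dimethyl)silyl]oxymethyl}-3-methylbut-2-enal F9. HF·pyridine would release 8. This fallback sets out from 7 and returns at 8.

## Further compounds

F1 | step 6 | tert-butyl (2-formyl-3-methylbut-2-enyl) carbonate | CC(C)=C(C=O)COC(=O)OC(C)(C)C
F2 | step 7 | 4-hydroxy-7-(1-hydroxyprop-2-enyl)-5,8,8-trimethyl-1-(3-methylbut-2-enyl)-3-(2-methylpropanoyl)bicyclo[3.3.1]non-3-ene-2,9-dione (carbinol epimers) | C=CC(O)[C@@H]1C[C@@]2(C)C(=O)[C@](CC=C(C)C)(C(=O)C(C(=O)C(C)C)=C2O)C1(C)C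
F3 | step 7 | 1-[4-methoxy-5,8,8-trimethyl-1-(3-methylbut-2-enyl)-3-(2-methylpropanoyl)-2,9-dioxobicyclo[3.3.1]non-3-en-7-yl]prop-2-enyl acetate (4-O-methyl isomer drawn) | C=CC(OC(C)=O)[C@@H]1C[C@@]2(C)C(=O)[C@](CC=C(C)C)(C(=O)C(C(=O)C(C)C)=C2OC)C1(C)C
F4 | step 7 | 4-methoxy-5,8,8-trimethyl-1-(3-methylbut-2-enyl)-3-(2-methylpropanoyl)-7-(prop-2-enyl)bicyclo[3.3.1]non-3-ene-2,9-dione | C=CC[C@@H]1C[C@@]2(C)C(=O)[C@](CC=C(C)C)(C(=O)C(C(=O)C(C)C)=C2OC)C1(C)C
F5 | step 7 | 4-methoxy-5,8,8-trimethyl-1,7-bis(3-methylbut-2-enyl)-3-(2-methylpropanoyl)bicyclo[3.3.1]non-3-ene-2,9-dione | CC(C)=CC[C@@H]1C[C@@]2(C)C(=O)[C@](CC=C(C)C)(C(=O)C(C(=O)C(C)C)=C2OC)C1(C)C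
F6 | step 8 | 7-ethenyl-4-hydroxy-5,8,8-trimethyl-1-(3-methylbut-2-enyl)-3-(2-methylpropanoyl)bicyclo[3.3.1]non-3-ene-2,9-dione | C=C[C@@H]1C[C@@]2(C)C(=O)[C@](CC=C(C)C)(C(=O)C(C(=O)C(C)C)=C2O)C1(C)C
F7 | step 8 | 4-hydroxy-7-(2-hydroxyethyl)-5,8,8-trimethyl-1-(3-methylbut-2-enyl)-3-(2-methylpropanoyl)bicyclo[3.3.1]non-3-ene-2,9-dione | OCC[C@@H]1C[C@@]2(C)C(=O)[C@](CC=C(C)C)(C(=O)C(C(=O)C(C)C)=C2O)C1(C)C
F8 | step 4 | 2-{[tert-butyl(dimethyl)silyl]oxymethyl}-3-methylbut-2-en-1-ol | CC(C)=C(CO)CO[Si](C)(C)C(C)(C)C
F9 | step 4 | 2-{[tert-butyl(dimethyl)silyl]oxymethyl}-3-methylbut-2-enal | CC(C)=C(C=O)CO[Si](C)(C)C(C)(C)C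
A1 | alternative 1 | 4-[(3,3-dimethyloxiran-2-yl)methyl]-3,5-dimethoxy-4-methylcyclohexa-2,5-dien-1-one (single enantiomer at the oxirane CH) | CC1(C)O[C@H]1CC2(C)C(OC)=CC(=O)C=C2OC
A2 | alternative 1 | 7-hydroxy-4-methoxy-5,8,8-trimethylbicyclo[3.3.1]non-3-ene-2,9-dione | O[C@H]1C[C@@]2(C)C(=O)[C@H](C(=O)C=C2OC)C1(C)C
A3 | alternative 2 | methyl 3-methyl-2-methylidene-3-[1-(3-methylbut-2-enyl)-2,4,6-trioxocyclohexyl]butyl carbonate | COC(=O)OCC(=C)C(C)(C)C1(CC=C(C)C)C(=O)CC(=O)CC1=O
A4 | alternative 2 | 8,8-dimethyl-7-methylidene-1-(3-methylbut-2-enyl)bicyclo[3.3.1]nonane-2,4,9-trione | C=C1C[C@H]2C(=O)[C@](CC=C(C)C)(C(=O)CC2=O)C1(C)C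
A5 | alternative 3 | 1-[2-{[tert-butyl(dimethyl)silyl]oxy}-1,4,4-trimethyl-3,5-bis(3-methylbut-2-enyl)cyclohex-2-en-1-yl]-3-ethoxyprop-2-yn-1-one (acyl arm and C5-ring prenyl cis) | CCOC#CC(=O)[C@@]1(C)C[C@@H](CC=C(C)C)C(C)(C)C(CC=C(C)C)=C1O[Si](C)(C)C(C)(C)C
A6 | alternative 3 | 2-ethoxy-5,8,8-trimethyl-1,7-bis(3-methylbut-2-enyl)bicyclo[3.3.1]non-2-ene-4,9-dione | CC(C)=CC[C@@H]1C[C@@]2(C)C(=O)[C@](CC=C(C)C)(C(OCC)=CC2=O)C1(C)C
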